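**Plan**
Retrosynthesis: cut C1′–C(trione) (reductive Knoevenagel); take the C4 carbinol and the C7 isopropenyl back to a C4 ketone and a C7 ester; cut C10–C1 together with C14–H (ring A, hydrogen-atom-transfer radical closure); then C10=C14 (methylenation), C1=C1′ (cross-metathesis) and C4–C5 (aldol).
Forward: ring B is bought as diethyl 4-oxocyclohexane-1,1-dicarboxylate. The C4–C1 chain is joined to C5 by aldol, the sulfone is put on C1′, the ring ketone becomes the C10=C14 methylene, ring A is closed, and the acyl trione is joined last.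
Enabling feature: C10 carries both the C14 methyl and the ring bond to C1. An exocyclic C10=C14 methylene on ring B that faces a C1=C1′ vinyl sulfone on the C5 chain gives both in one radical event.
Stereochemistry: the L-proline aldol sets C5 and C4. With the C7 gem-diester holding the chain equatorial, these two centres direct C10 and C1 in the ring closure and are then erased (C4 oxidised, C5 equilibrated to the trans fusion). C7 is set by equilibration after decarboxylation; the C4 carbinol by α-face epoxidation and hydride opening.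

Key step: step 5

Convention: eudesmane numbering (C14 = methyl on C10, C15 = methyl on C4, C1′ = exocyclic carbon on C1); β is the face of C14.
Remark: the acyl trione unit is written as the enol tautomer of the target; its tautomers interconvert freely, so no step is spent on fixing one.

Step 1
Reactants: 1 diethyl 4-oxocyclohexane-1,1-dicarboxylate; 2 pent-4-enal
Product: 3 diethyl (3S)-3-[(1S)-1-hydroxypent-4-en-1-yl]-4-oxocyclohexane-1,1-dicarboxylate (anti aldol)
Conditions: L-proline (30 mol%), DMSO, 1 in excess (4 equiv), 2 added slowly, 4 °C → rt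
Reagents that add atoms: none
Why: Proline-catalysed enamine aldol of a 4,4-disubstituted cyclohexanone, whose acid-directed chair transition state should give the anti adduct with (S) at the ring carbon (later C5) and (S) at the carbinol (later C4), while excess ketone and slow addition hold back self-condensation of the unbranched aldehyde.

Step 2
Reactants: 3 the anti aldol
Product: 4 diethyl (3S)-3-[(1S)-1-(tert-butyldimethylsilyloxy)pent-4-en-1-yl]-4-oxocyclohexane-1,1-dicarboxylate
Conditions: TBSOTf, 2,6-lutidine, CH2Cl2, −78 → 0 °C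
Reagents that add atoms: tert-butyldimethylsilyl trifluoromethanesulfonate, CC(C)(C)[Si](C)(C)OS(=O)(=O)C(F)(F)F
Why: Silyl ether formation, which blocks retro-aldol and β-elimination during methylenation, keeps the oxygen from adding to the vinyl sulfone and supplies the bulky group that later steers the ring closure.

Step 3
Reactants: 4 the silyl ether; 5 phenyl vinyl sulfone
Product: 6 diethyl (3S)-3-[(1S,4E)-1-(tert-butyldimethylsilyloxy)-5-(phenylsulfonyl)pent-4-en-1-yl]-4-oxocyclohexane-1,1-dicarboxylate
Conditions: Hoveyda–Grubbs II (5 mol%), 5 (2 equiv), CH2Cl2, 40 °C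
Reagents that add atoms: none
Why: Olefin cross-metathesis of a terminal alkene with an electron-poor vinyl sulfone that does not homodimerise should give the E-vinyl sulfone, and it is run before methylenation because a C10 methylene would ring-close onto the terminal alkene.

Step 4
Reactants: 6 the keto vinyl sulfone
Product: 7 diethyl (3R)-3-[(1S,4E)-1-(tert-butyldimethylsilyloxy)-5-(phenylsulfonyl)pent-4-en-1-yl]-4-methylidenecyclohexane-1,1-dicarboxylate
Conditions: Zn, CH2Br2, TiCl4, THF/CH2Cl2, 0 °C → rt
Reagents that add atoms: dibromomethane, BrCBr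
Why: Takai–Lombardo methylenation is non-basic, so C5 should not epimerise, the silyloxy group should not eliminate and the vinyl sulfone should not be attacked or isomerised, and the reagent leaves esters alone.

Step 5
Reactants: 7 the methylene vinyl sulfone
Product: 8 cis-fused decalin: diethyl 4α-(tert-butyldimethylsilyloxy)-10β-methyl-1β-[(phenylsulfonyl)methyl]-5βH-decalin-7,7-dicarboxylate
Conditions: Fe(acac)3 (30 mol%), PhSiH3 (3 equiv), EtOH/ethylene glycol 5:1, 0.02 M, 60 °C; chromatography to remove any trans-fused isomer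
Reagents that add atoms: none
Why: The iron hydride formed from Fe(acac)3 and PhSiH3 transfers a hydrogen atom to C14 of the electron-rich 1,1-disubstituted alkene, the tertiary C10 radical adds 6-exo-trig to C1 of the E-vinyl sulfone and so closes ring A, and the α-sulfonyl radical is reduced by iron(II) and protonated by ethanol. The closest known reaction type is the hydrogen-atom-transfer-initiated intramolecular Giese cyclisation (iron-mediated reductive olefin coupling) that builds quaternary centres. C10 is set by C5 and C4 together: one C7 ester is always axial, which forbids an axial C5 chain, and of the two chair closures from the equatorial chain only the one on the axial face of C10 (cis ring fusion, C14 cis to H5) keeps the C4 silyloxy group equatorial, whereas the trans closure would place it 1,3-diaxial to the new C10 methyl. C1 is set by the chair in which the sulfonylvinyl carbon is pseudo-equatorial, which puts C1′ cis to C14. The step needs hydrogen-atom transfer to the methylene and not to the vinyl sulfone, which the preference of the metal hydride for the electron-rich alkene should secure, and it needs the trans-fused diastereomer to be removed here, because after steps 7 and 8 that isomer would end in the enantiomeric series.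

Step 6
Reactants: 8 the cis-fused silyl ether
Product: 9 diethyl 4α-hydroxy-10β-methyl-1β-[(phenylsulfonyl)methyl]-5βH-decalin-7,7-dicarboxylate
Conditions: HF·pyridine, THF, 0 °C → rt
Reagents that add atoms: none
Why: Fluoride cleavage of the silyl ether under conditions to which esters and the sulfone are inert.

Step 7
Reactants: 9 the 4α-alcohol
Product: 10 diethyl 10β-methyl-4-oxo-1β-[(phenylsulfonyl)methyl]-5βH-decalin-7,7-dicarboxylate (cis-fused ketone)
Conditions: Dess–Martin periodinane, NaHCO3, CH2Cl2, rt
Reagents that add atoms: none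
Why: Dess–Martin oxidation of the secondary alcohol removes the C4 stereocentre, whose relay role is over, and makes C5 epimerisable.

Step 8
Reactants: 10 the cis-fused keto diester
Product: 12 ethyl 10β-methyl-4-oxo-1β-[(phenylsulfonyl)methyl]-5αH-decalin-7β-carboxylate (trans-fused keto ester), via C5/C7-epimeric monoester 11 (not isolated)
Conditions: LiCl, H2O, DMSO, 150 °C; then NaOEt (0.3 equiv), EtOH, rt
Reagents that add atoms: none
Why: Krapcho dealkoxycarbonylation removes one ester, and ethoxide then equilibrates C5 through the ketone enolate to the trans fusion and C7 through the ester enolate to the equatorial β-ester, both thermodynamic positions, with a minor axial-ester epimer expected that can be separated and re-equilibrated.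

Step 9
Reactants: 12 the trans-fused keto ester
Product: 13 ethyl 10β-methyl-4-methylidene-1β-[(phenylsulfonyl)methyl]-5αH-decalin-7β-carboxylate
Conditions: Ph3PCH3Br, KOtBu, toluene, 0 → 80 °C
Reagents that add atoms: methyltriphenylphosphonium bromide, C[P+](c1ccccc1)(c1ccccc1)c1ccccc1.[Br-]
Why: Wittig methylenation of a 4-oxo decalin with an angular methyl is a standard way to the 4(15)-alkene, the ylide is not basic enough to deprotonate the sulfone, and the basic medium only reinforces the trans fusion.

Step 10
Reactants: 13 the 4(15)-alkene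
Product: 14 ethyl 4α,15-epoxy-10β-methyl-1β-[(phenylsulfonyl)methyl]-5αH-decalin-7β-carboxylate (oxygen α, CH2 β)
Conditions: mCPBA, NaHCO3, CH2Cl2, 0 °C
Reagents that add atoms: 3-chloroperbenzoic acid, OOC(=O)c1cccc(Cl)c1
Why: Prilezhaev epoxidation in which the peracid should approach from the equatorial α face because the axial β face is shielded by the 1,3-diaxial C14 methyl, which places the oxygen α at C4.

Step 11
Reactants: 14 the epoxy ester
Product: 15 lithium 4α,15-epoxy-10β-methyl-1β-[(phenylsulfonyl)methyl]-5αH-decalin-7β-carboxylate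
Conditions: LiOH·H2O (1.1 equiv), THF/H2O, rt; evaporate, dry azeotropically (toluene)
Reagents that add atoms: lithium hydroxide, [Li+].[OH-]
Why: Saponification gives the carboxylate salt, the form in which the C7 acyl group survives the hydride of the next step, and the hindered spiro-epoxide should tolerate cold hydroxide.

Step 12
Reactants: 15 the lithium epoxy carboxylate
Product: 16 4α-hydroxy-4β,10β-dimethyl-1β-[(phenylsulfonyl)methyl]-5αH-decalin-7β-carboxylic acid
Conditions: LiEt3BH (3 equiv), THF, 0 → 50 °C; then cold aq. HCl to pH 3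
Reagents that add atoms: none
Why: Triethylborohydride opens the epoxide by SN2 attack at the primary C15 and so gives the 4α-hydroxy-4β-methyl carbinol with the configuration fixed in step 10, while a carboxylate salt is not reduced by this reagent.

Step 13
Reactants: 16 the hydroxy acid
Product: 17 1-{4α-hydroxy-4β,10β-dimethyl-1β-[(phenylsulfonyl)methyl]-5αH-decalin-7β-yl}ethanone
Conditions: MeLi (6 equiv), THF, 0 °C → rt; inverse quench into cold 1 M HCl
Reagents that add atoms: methyllithium, [Li]C
Why: Addition of methyllithium to a lithium carboxylate stops at the gem-diolate and gives the methyl ketone on hydrolysis, the extra equivalents being held by the alkoxide and the α-sulfonyl carbanion, which are reprotonated on quench.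

Step 14
Reactants: 17 the methyl ketone
Product: 18 1β-[(phenylsulfonyl)methyl]eudesm-11-en-4α-ol
Conditions: Ph3PCH3Br, KOtBu, THF, 0 °C → rt
Reagents that add atoms: methyltriphenylphosphonium bromide, C[P+](c1ccccc1)(c1ccccc1)c1ccccc1.[Br-]
Why: Wittig methylenation of an unhindered methyl ketone gives the isopropenyl group, and the basic ylide can only equilibrate C7 towards the equatorial acetyl already present.

Step 15
Reactants: 18 the hydroxy sulfone
Product: 20 4α-hydroxyeudesm-11-ene-1β-carbaldehyde (CHO carbon = C1′), via α-trimethylsilyloxy sulfone 19 (not isolated)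
Conditions: n-BuLi (2.2 equiv), THF, −78 °C; then Me3SiOOSiMe3 (2 equiv), −78 °C → rt; aq. NH4Cl
Reagents that add atoms: bis(trimethylsilyl) peroxide, C[Si](C)(C)OO[Si](C)(C)C
Why: Oxidative desulfonylation, in which the α-sulfonyl carbanion attacks the peroxide oxygen and the α-silyloxy sulfone collapses to the aldehyde with loss of sulfinate, C1 itself not being touched.

Step 16
Reactants: 21 phloroglucinol
Product: 22 3-methyl-1-(2,4,6-trihydroxyphenyl)butan-1-one
Conditions: 3-methylbutanoyl chloride, AlCl3, PhNO2/CS2, 50 °C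
Reagents that add atoms: 3-methylbutanoyl chloride, CC(C)CC(=O)Cl
Why: Friedel–Crafts C-acylation of a very electron-rich arene, the first acyl group deactivating the ring against a second.

Step 17
Reactants: 22 the acylphloroglucinol
Product: 23 3,5-dihydroxy-6,6-dimethyl-2-(3-methylbutanoyl)cyclohexa-2,4-dien-1-one (acyl trione)
Conditions: NaOMe (3 equiv), MeI (2.2 equiv), MeOH, 0 °C → rt
Reagents that add atoms: iodomethane, CI
Why: Base-mediated C-methylation of the acylphloroglucinol, in which the once-methylated ring carbon is still enolisable and takes the second methyl, so the ring is dearomatised to the gem-dimethyl trione, with under- and over-methylated products to be separated.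

Step 18
Reactants: 20 the aldehyde; 23 the acyl trione
Product: 25 the target CNP0490948.1, via Knoevenagel alkylidene trione 24 (not isolated)
Conditions: L-proline (20 mol%), Hantzsch ester (1.2 equiv), CH2Cl2, rt
Reagents that add atoms: none
Why: Amine-catalysed Knoevenagel condensation at the free ring carbon of the trione followed in the same pot by conjugate hydride transfer from the Hantzsch ester to the alkylidene trione (three-component reductive alkylation), which forms no stereocentre and leaves the tertiary alcohol and the isopropenyl group alone.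

**Compound list**
1 | diethyl 4-oxocyclohexane-1,1-dicarboxylate | CCOC(=O)C1(CCC(=O)CC1)C(=O)OCC | starting material
2 | pent-4-enal | C=CCCC=O | starting material
3 | diethyl (3S)-3-[(1S)-1-hydroxypent-4-en-1-yl]-4-oxocyclohexane-1,1-dicarboxylate | O=C1CCC(C(=O)OCC)(C(=O)OCC)C[C@H]1[C@@H](O)CCC=C | intermediate
4 | diethyl (3S)-3-[(1S)-1-(tert-butyldimethylsilyloxy)pent-4-en-1-yl]-4-oxocyclohexane-1,1-dicarboxylate | O=C1CCC(C(=O)OCC)(C(=O)OCC)C[C@H]1[C@@H](O[Si](C)(C)C(C)(C)C)CCC=C | intermediate
5 | phenyl vinyl sulfone | C=CS(=O)(=O)c1ccccc1 | starting material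
6 | diethyl (3S)-3-[(1S,4E)-1-(tert-butyldimethylsilyloxy)-5-(phenylsulfonyl)pent-4-en-1-yl]-4-oxocyclohexane-1,1-dicarboxylate | O=C1CCC(C(=O)OCC)(C(=O)OCC)C[C@H]1[C@@H](O[Si](C)(C)C(C)(C)C)CC/C=C/S(=O)(=O)c1ccccc1 | intermediate
7 | diethyl (3R)-3-[(1S,4E)-1-(tert-butyldimethylsilyloxy)-5-(phenylsulfonyl)pent-4-en-1-yl]-4-methylidenecyclohexane-1,1-dicarboxylate | C=C1CCC(C(=O)OCC)(C(=O)OCC)C[C@H]1[C@@H](O[Si](C)(C)C(C)(C)C)CC/C=C/S(=O)(=O)c1ccccc1 | intermediate
8 | diethyl 4α-(tert-butyldimethylsilyloxy)-10β-methyl-1β-[(phenylsulfonyl)methyl]-5βH-decalin-7,7-dicarboxylate (cis-fused) | CCOC(=O)C1(C(=O)OCC)CC[C@]2(C)[C@@H](CS(=O)(=O)c3ccccc3)CC[C@H](O[Si](C)(C)C(C)(C)C)[C@@H]2C1 | intermediate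
9 | diethyl 4α-hydroxy-10β-methyl-1β-[(phenylsulfonyl)methyl]-5βH-decalin-7,7-dicarboxylate | CCOC(=O)C1(C(=O)OCC)CC[C@]2(C)[C@@H](CS(=O)(=O)c3ccccc3)CC[C@H](O)[C@@H]2C1 | intermediate
10 | diethyl 10β-methyl-4-oxo-1β-[(phenylsulfonyl)methyl]-5βH-decalin-7,7-dicarboxylate (cis-fused) | CCOC(=O)C1(C(=O)OCC)CC[C@]2(C)[C@@H](CS(=O)(=O)c3ccccc3)CCC(=O)[C@@H]2C1 | intermediate
11 | ethyl 10β-methyl-4-oxo-1β-[(phenylsulfonyl)methyl]decalin-7-carboxylate, mixture of C5 and C7 epimers | CCOC(=O)C1CC[C@]2(C)[C@@H](CS(=O)(=O)c3ccccc3)CCC(=O)C2C1 | intermediate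
12 | ethyl 10β-methyl-4-oxo-1β-[(phenylsulfonyl)methyl]-5αH-decalin-7β-carboxylate (trans-fused) | CCOC(=O)[C@H]1CC[C@]2(C)[C@@H](CS(=O)(=O)c3ccccc3)CCC(=O)[C@H]2C1 | intermediate
13 | ethyl 10β-methyl-4-methylidene-1β-[(phenylsulfonyl)methyl]-5αH-decalin-7β-carboxylate | CCOC(=O)[C@H]1CC[C@]2(C)[C@@H](CS(=O)(=O)c3ccccc3)CCC(=C)[C@H]2C1 | intermediate
14 | ethyl 4α,15-epoxy-10β-methyl-1β-[(phenylsulfonyl)methyl]-5αH-decalin-7β-carboxylate | CCOC(=O)[C@H]1CC[C@]2(C)[C@@H](CS(=O)(=O)c3ccccc3)CC[C@]4(OC4)[C@H]2C1 | intermediate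
15 | lithium 4α,15-epoxy-10β-methyl-1β-[(phenylsulfonyl)methyl]-5αH-decalin-7β-carboxylate | [Li+].[O-]C(=O)[C@H]1CC[C@]2(C)[C@@H](CS(=O)(=O)c3ccccc3)CC[C@]4(OC4)[C@H]2C1 | intermediate
16 | 4α-hydroxy-4β,10β-dimethyl-1β-[(phenylsulfonyl)methyl]-5αH-decalin-7β-carboxylic acid | OC(=O)[C@H]1CC[C@]2(C)[C@@H](CS(=O)(=O)c3ccccc3)CC[C@](C)(O)[C@H]2C1 | intermediate
17 | 1-{4α-hydroxy-4β,10β-dimethyl-1β-[(phenylsulfonyl)methyl]-5αH-decalin-7β-yl}ethanone | CC(=O)[C@H]1CC[C@]2(C)[C@@H](CS(=O)(=O)c3ccccc3)CC[C@](C)(O)[C@H]2C1 | intermediate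
18 | 1β-[(phenylsulfonyl)methyl]eudesm-11-en-4α-ol | C=C(C)[C@H]1CC[C@]2(C)[C@@H](CS(=O)(=O)c3ccccc3)CC[C@](C)(O)[C@H]2C1 | intermediate
19 | 1β-[(phenylsulfonyl)(trimethylsilyloxy)methyl]eudesm-11-en-4α-ol (C1′ epimers) | C=C(C)[C@H]1CC[C@]2(C)[C@@H](C(O[Si](C)(C)C)S(=O)(=O)c3ccccc3)CC[C@](C)(O)[C@H]2C1 | intermediate
20 | 4α-hydroxyeudesm-11-ene-1β-carbaldehyde | C=C(C)[C@H]1CC[C@]2(C)[C@@H](C=O)CC[C@](C)(O)[C@H]2C1 | intermediate
21 | phloroglucinol | Oc1cc(O)cc(O)c1 | starting material
22 | 3-methyl-1-(2,4,6-trihydroxyphenyl)butan-1-one | CC(C)CC(=O)c1c(O)cc(O)cc1O | intermediate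
23 | 3,5-dihydroxy-6,6-dimethyl-2-(3-methylbutanoyl)cyclohexa-2,4-dien-1-one | CC(C)CC(=O)C1=C(O)C=C(O)C(C)(C)C1=O | intermediate
24 | Knoevenagel adduct: the C1′ alkylidene of 23 on the eudesmane aldehyde (alkene geometry open) | C=C(C)[C@H]1CC[C@]2(C)[C@@H](C=C3C(=O)C(C)(C)C(=O)C(C(=O)CC(C)C)=C3O)CC[C@](C)(O)[C@H]2C1 | intermediate
25 | CNP0490948.1 | C=C(C)[C@H]1CC[C@]2(C)[C@@H](CC3=C(O)C(C)(C)C(=O)C(C(=O)CC(C)C)=C3O)CC[C@](C)(O)[C@H]2C1 | target

**Count**
Total steps: 18 (16 in the main line, 2 for the acyl trione). Longest linear sequence: 16 steps (steps 1–15 and 18).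

**Steps most likely to fail**

Step 5. The tertiary radical may also close on the equatorial face of C10 (trans ring closure) despite the silyloxy bias, or be reduced before it closes. The first process would feed the enantiomeric series after steps 7 and 8. The fallback sets out from 1 and 2 and returns at 12. It runs the antipodal aldol series and closes the ring at the ketone oxidation level, where C4 is sp2, no 1,3-diaxial penalty opposes the chair–chair trans closure, and that closure is the productive one. D-Proline aldol gives the antipodal aldol F1. Silylation gives the silyl ether F2. Cross-metathesis with 5 gives the vinyl sulfone F3. Takai–Lombardo methylenation gives the methylene compound F4. HF·pyridine gives the homoallylic alcohol F5. Buffered Dess–Martin oxidation gives the β,γ-unsaturated ketone F6, to be used crude because its C5 is now enolisable. The same iron hydride conditions should then give the trans-fused keto diester F7, which enters the conditions of step 8 and gives 12.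

Step 1. Self-aldolisation and dehydration of the unbranched aldehyde may outrun the enamine pathway, and the anti/syn ratio may be low. The fallback sets out from 1 (with 2 and 5) and returns at 7. It makes C4–C5 by allylboration, which does not depend on enamine catalysis and brings the methylene with it. LiHMDS and PhNTf2 convert 1 into the enol triflate F8. Palladium-catalysed coupling with bis(pinacolatoboryl)methane gives the allylboronate F9. Cross-metathesis of 2 with 5 gives (E)-5-(phenylsulfonyl)pent-4-enal F10. Chiral phosphoric acid-catalysed allylboration of F10 with F9 should pass through the chair transition state, in which the ring CH2 lies trans to the CH2B group and the adduct is therefore anti; the catalyst enantiomer is chosen for the (1S) carbinol. This gives the homoallylic alcohol F11, and silylation (TBSOTf, 2,6-lutidine) gives 7.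

Step 15. Oxygen transfer to the hindered dilithiated substrate may be incomplete, and unreacted carbanion may add to the aldehyde as it forms. The fallback sets out from 18 and returns at 20. The dianion of 18 (n-BuLi, 2.2 equiv) is sulfenylated with dimethyl disulfide to the α-(methylthio) sulfone F12, a monothioacetal S,S-dioxide. Thiophile-assisted hydrolysis (CuCl2, wet MeCN, rt) should then expel sulfinate and thiol and give 20.

**Further compounds**
F1 | step 5 | diethyl (3R)-3-[(1R)-1-hydroxypent-4-en-1-yl]-4-oxocyclohexane-1,1-dicarboxylate | O=C1CCC(C(=O)OCC)(C(=O)OCC)C[C@@H]1[C@H](O)CCC=C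
F2 | step 5 | diethyl (3R)-3-[(1R)-1-(tert-butyldimethylsilyloxy)pent-4-en-1-yl]-4-oxocyclohexane-1,1-dicarboxylate | O=C1CCC(C(=O)OCC)(C(=O)OCC)C[C@@H]1[C@H](O[Si](C)(C)C(C)(C)C)CCC=C
F3 | step 5 | diethyl (3R)-3-[(1R,4E)-1-(tert-butyldimethylsilyloxy)-5-(phenylsulfonyl)pent-4-en-1-yl]-4-oxocyclohexane-1,1-dicarboxylate | O=C1CCC(C(=O)OCC)(C(=O)OCC)C[C@@H]1[C@H](O[Si](C)(C)C(C)(C)C)CC/C=C/S(=O)(=O)c1ccccc1
F4 | step 5 | diethyl (3S)-3-[(1R,4E)-1-(tert-butyldimethylsilyloxy)-5-(phenylsulfonyl)pent-4-en-1-yl]-4-methylidenecyclohexane-1,1-dicarboxylate | C=C1CCC(C(=O)OCC)(C(=O)OCC)C[C@@H]1[C@H](O[Si](C)(C)C(C)(C)C)CC/C=C/S(=O)(=O)c1ccccc1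
F5 | step 5 | diethyl (3S)-3-[(1R,4E)-1-hydroxy-5-(phenylsulfonyl)pent-4-en-1-yl]-4-methylidenecyclohexane-1,1-dicarboxylate | C=C1CCC(C(=O)OCC)(C(=O)OCC)C[C@@H]1[C@H](O)CC/C=C/S(=O)(=O)c1ccccc1
F6 | step 5 | diethyl (3S)-4-methylidene-3-[(4E)-5-(phenylsulfonyl)pent-4-enoyl]cyclohexane-1,1-dicarboxylate | C=C1CCC(C(=O)OCC)(C(=O)OCC)C[C@@H]1C(=O)CC/C=C/S(=O)(=O)c1ccccc1
F7 | step 5 | diethyl 10β-methyl-4-oxo-1β-[(phenylsulfonyl)methyl]-5αH-decalin-7,7-dicarboxylate (trans-fused) | CCOC(=O)C1(C(=O)OCC)CC[C@]2(C)[C@@H](CS(=O)(=O)c3ccccc3)CCC(=O)[C@H]2C1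
F8 | step 1 | diethyl 4-(trifluoromethylsulfonyloxy)cyclohex-3-ene-1,1-dicarboxylate | CCOC(=O)C1(C(=O)OCC)CC=C(OS(=O)(=O)C(F)(F)F)CC1
F9 | step 1 | diethyl 4-[(4,4,5,5-tetramethyl-1,3,2-dioxaborolan-2-yl)methyl]cyclohex-3-ene-1,1-dicarboxylate | CCOC(=O)C1(C(=O)OCC)CC=C(CB2OC(C)(C)C(C)(C)O2)CC1
F10 | step 1 | (E)-5-(phenylsulfonyl)pent-4-enal | O=CCC/C=C/S(=O)(=O)c1ccccc1
F11 | step 1 | diethyl (3R)-3-[(1S,4E)-1-hydroxy-5-(phenylsulfonyl)pent-4-en-1-yl]-4-methylidenecyclohexane-1,1-dicarboxylate | C=C1CCC(C(=O)OCC)(C(=O)OCC)C[C@H]1[C@@H](O)CC/C=C/S(=O)(=O)c1ccccc1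
F12 | step 15 | 1β-[(methylthio)(phenylsulfonyl)methyl]eudesm-11-en-4α-ol (C1′ epimers) | C=C(C)[C@H]1CC[C@]2(C)[C@@H](C(SC)S(=O)(=O)c3ccccc3)CC[C@](C)(O)[C@H]2C1
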